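**Plan**

1. Target: 3-O-caffeoyl-4-O-p-coumaroylquinic acid in the natural (−)-quinic acid configuration. Quinic acid numbering is used throughout: C1 quaternary (OH, CO2H = C7), C3–O caffeoyl, C4–O p-coumaroyl, C5–OH; O1, O3 and O4 lie on one face of the cyclohexane, O5 and C7 on the other.
2. Enabling feature: ring carbons C4 and C5 carry vicinal trans oxygens (O4 ester, O5 hydroxyl). They can therefore be an alkene of the six-membered ring, and cutting C4=C5 leaves an acyclic 1,7-diene that already holds C1 and C3.
3. Cuts, in retrosynthetic order: the two cinnamoyl C–O ester bonds at O3 and O4; C5–O and C4–O (through the 1,5-lactone and a 4,5-epoxide back to the alkene); the ring bond C4=C5; C3–C4 (acyl–vinyl coupling); C1–C6 (enolate allylation).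
4. Forward: (R)-malic acid is locked as a pivalaldehyde dioxolanone, allylated at C1, and its side-arm carboxyl is turned into a vinyl ketone and reduced. Ring-closing metathesis then closes the only carbocycle. Epoxidation, saponification/lactonisation and stepwise acylation complete the molecule.
5. Stereochemistry: C1 comes from (R)-malic acid (alkylation with retention, relayed by the acetal centre). C3 is set by CBS reduction. C4 and C5 are set by O3-directed epoxidation and anti opening at C5 by the C1 carboxyl. Both E-alkenes come from the cinnamic acids.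

Key step: step 5

Assumption: the hydroxyls of the 1,5-lactone 11 are taken to react with acylating agents in the order equatorial O3 > tertiary O1 > axial O4, as is usual for this bicyclic lactone.

**Route**

Step 1
Reactants: 1 (R)-malic acid
Product: 2 2-[(2R,4R)-2-tert-butyl-5-oxo-1,3-dioxolan-4-yl]acetic acid (tert-butyl cis to the CH2CO2H arm)
Conditions: t-BuCHO (1.5 equiv), cat. p-TsOH·H2O, cat. H2SO4, pentane, reflux, Dean–Stark; recrystallisation
Reagents that add atoms: pivalaldehyde, CC(C)(C)C=O
Why: Acid-catalysed acetalisation of the α-hydroxy acid unit is reversible, so the new acetal carbon should settle under thermodynamic control with tert-butyl cis to the side arm (2R), crystallisation should remove the minor trans isomer, and the malic stereocentre is not touched.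

Step 2
Reactants: 2 cis-dioxolanone acetic acid; 3 allyl bromide
Product: 4 2-[(2R,4R)-4-allyl-2-tert-butyl-5-oxo-1,3-dioxolan-4-yl]acetic acid (allyl trans to tert-butyl)
Conditions: LiN(SiMe3)2 (2.2 equiv), THF, −78 °C; 3, −78 to −20 °C; 1 M HCl work-up
Reagents that add atoms: none
Why: Enolate alkylation with self-regeneration of the stereocentre: the carboxylate/ring-enolate dianion is attacked by allyl bromide on the face anti to the tert-butyl group of the acetal, which is where the hydrogen was, so quaternary C1 forms with net retention in the (R) configuration the target needs.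

Step 3
Reactants: 4 allylated dioxolanone acetic acid
Product: 6 (2R,5R)-5-allyl-2-tert-butyl-5-(2-oxobut-3-en-1-yl)-1,3-dioxolan-4-one, via acid chloride 5 (not isolated)
Conditions: (COCl)2, cat. DMF, CH2Cl2, 0 °C to rt, evaporate; then Bu3SnCH=CH2 (1.1 equiv), Pd(PPh3)4 (3 mol%), THF, 50 °C
Reagents that add atoms: oxalyl chloride, O=C(Cl)C(=O)Cl (chlorine of 5 only); tributyl(vinyl)stannane, C=C[Sn](CCCC)(CCCC)CCCC
Why: Stille acylation: oxidative addition of acid chloride 5 to zerovalent palladium, vinyl transfer from tin and reductive elimination form the C3–C4 bond and give the vinyl ketone under neutral conditions that leave the dioxolanone, the allyl group and C1 alone.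

Step 4
Reactants: 6 vinyl ketone
Product: 7 (2R,5R)-5-allyl-2-tert-butyl-5-[(2R)-2-hydroxybut-3-en-1-yl]-1,3-dioxolan-4-one
Conditions: (S)-2-methyl-CBS-oxazaborolidine (0.5 equiv), catecholborane (1.5 equiv), toluene, −78 °C; MeOH quench, pH 7 buffer work-up
Reagents that add atoms: none
Why: Corey–Bakshi–Shibata reduction: the ketone binds the oxazaborolidine–borane complex with the vinyl group as the larger substituent and receives hydride on one face, which should set C3 as the (R)-allylic alcohol under reagent control, while catecholborane at low temperature reduces only the carbonyl (1,2) and spares the dioxolanone and both alkenes.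

Step 5
Reactants: 7 hydroxy diene (dioxolanone-protected 2-allyl-2,4-dihydroxyhex-5-enoate)
Product: 8 (2R,5R,9R)-2-tert-butyl-9-hydroxy-1,3-dioxaspiro[4.5]dec-7-en-4-one (C4=C5 cyclohexene; 3-OH cis to O1)
Conditions: second-generation Grubbs catalyst RuCl2(=CHPh)(PCy3)(H2IMes) (3 mol%), CH2Cl2 (0.01 M), 40 °C
Reagents that add atoms: none
Why: After loss of PCy3 the ruthenium benzylidene undergoes [2+2] cycloaddition and cycloreversion with the unhindered allyl terminus of 7, and the new alkylidene engages the vinyl carbinol terminus intramolecularly through a second ruthenacyclobutane that collapses to the C4=C5 double bond, with ethylene leaving as the driving force. The closest known reaction type is the ring-closing olefin metathesis of hydroxylated 1,7-dienes to cyclohex-2-en-1-ols. The one ring formed, the carbocycle, closes by olefin metathesis as a six-membered cycloalkene spiro-fused at C1 to the existing dioxolanone. No stereocentre is created: C1 and C3 pass through unchanged and the cis geometry of the new alkene is imposed by the six-membered ring. The step needs cyclisation to win over oligomerisation and over ruthenium-hydride isomerisation of the allylic alcohol, which is secured by two monosubstituted terminal alkenes, the quaternary C1 that folds the chain (Thorpe–Ingold effect), high dilution and a short reaction time. Keeping O1 and the carboxyl locked in the dioxolanone also removes the γ-lactonisation that an open γ-hydroxy ester would undergo, so the C3 hydroxyl can stay free for the next step.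

Step 6
Reactants: 8 spiro cyclohexenol
Product: 9 (2R,5S)-2-tert-butyl-7,8-epoxy-9-hydroxy-1,3-dioxaspiro[4.5]decan-4-one with the oxirane oxygen cis to the 9-hydroxyl and to O1 (4,5-epoxide on the O3 face)
Conditions: mCPBA (1.3 equiv), CH2Cl2, 0 °C to rt
Reagents that add atoms: mCPBA (3-chloroperbenzoic acid), O=C(OO)c1cccc(Cl)c1
Why: Henbest hydroxyl-directed peracid epoxidation: hydrogen bonding of the allylic C3–OH to the peracid delivers oxygen to the C4=C5 face syn to O3, which is also the face away from the carbonyl arm C7, so C4 and C5 are set as the cis-epoxy alcohol.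

Step 7
Reactants: 9 cis-epoxy alcohol
Product: 11 (−)-quinide (quinic acid 1,5-lactone), via epoxy hydroxy acid 10 (not isolated)
Conditions: LiOH (3 equiv), THF/H2O, 0 °C to rt; then 1 M HCl to pH 1–2, rt
Reagents that add atoms: water, O (delivered as hydroxide by LiOH)
Why: Saponification of the acylal-type dioxolanone releases pivalaldehyde and the C1 carboxylate, and on acidification the carboxyl, which sits on the face opposite the oxirane, opens the protonated epoxide intramolecularly at C5 in a trans-diaxial (Fürst–Plattner) 5-exo lactonisation with inversion, so O5 ends trans and O4 cis to O3, while attack at C4 would give the more strained [2.2.2] lactone and is also slowed by the adjacent C3–OH.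

Step 8
Reactants: 12 caffeic acid
Product: 13 (E)-3-(3,4-diacetoxyphenyl)prop-2-enoic acid
Conditions: Ac2O, pyridine, cat. DMAP, rt; H2O work-up
Reagents that add atoms: acetic anhydride, CC(=O)OC(C)=O
Why: DMAP-catalysed O-acetylation of both phenols, with any mixed anhydride at the carboxyl hydrolysed on aqueous work-up and the E-alkene untouched.

Step 9
Reactants: 13 di-O-acetylcaffeic acid
Product: 14 (E)-3-(3,4-diacetoxyphenyl)prop-2-enoyl chloride
Conditions: (COCl)2, cat. DMF, CH2Cl2, 0 °C to rt
Reagents that add atoms: oxalyl chloride, O=C(Cl)C(=O)Cl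
Why: Acid chloride formation through the chloroiminium species from DMF and oxalyl chloride, under which aryl acetates and the E-alkene are stable.

Step 10
Reactants: 11 (−)-quinide; 14 di-O-acetylcaffeoyl chloride
Product: 15 3-O-[(E)-3,4-diacetoxycinnamoyl]-1,5-quinide
Conditions: 14 (1.0 equiv, slow addition), pyridine/CH2Cl2, −20 to 0 °C
Reagents that add atoms: none
Why: Acylation with an acid chloride under plain pyridine catalysis at low temperature should be kinetically selective for the unhindered equatorial secondary C3–OH over the tertiary C1–OH and the axial, doubly flanked C4–OH of the bicyclic lactone.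

Step 11
Reactants: 15 3-O-acyl quinide
Product: 16 1-O-(2,2,2-trichloroethoxycarbonyl)-3-O-[(E)-3,4-diacetoxycinnamoyl]-1,5-quinide (1-O-Troc)
Conditions: TrocCl (1.3 equiv), pyridine, CH2Cl2, 0 °C to rt
Reagents that add atoms: 2,2,2-trichloroethyl chloroformate, O=C(Cl)OCC(Cl)(Cl)Cl
Why: Carbonate formation with a chloroformate should take place next at the exposed bridgehead C1–OH, which is more accessible than the axial C4–OH wedged between the C3 ester and the lactone bridge, and the Troc group is orthogonal to acetates, cinnamates and the lactone.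

Step 12
Reactants: 17 p-coumaric acid
Product: 18 (E)-3-(4-acetoxyphenyl)prop-2-enoic acid
Conditions: Ac2O, pyridine, cat. DMAP, rt; H2O work-up
Reagents that add atoms: acetic anhydride, CC(=O)OC(C)=O
Why: DMAP-catalysed O-acetylation of the phenol, as in step 8.

Step 13
Reactants: 18 4-O-acetyl-p-coumaric acid
Product: 19 (E)-3-(4-acetoxyphenyl)prop-2-enoyl chloride
Conditions: (COCl)2, cat. DMF, CH2Cl2, 0 °C to rt
Reagents that add atoms: oxalyl chloride, O=C(Cl)C(=O)Cl
Why: Acid chloride formation through the DMF-derived chloroiminium species, as in step 9.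

Step 14
Reactants: 16 1-O-Troc-3-O-acyl quinide; 19 4-O-acetyl-p-coumaroyl chloride
Product: 20 1-O-Troc-3-O-[(E)-3,4-diacetoxycinnamoyl]-4-O-[(E)-4-acetoxycinnamoyl]-1,5-quinide
Conditions: 19 (1.5 equiv), DMAP (0.3 equiv), pyridine, CH2Cl2, rt
Reagents that add atoms: none
Why: DMAP-catalysed acylation through the acylpyridinium ion forces esterification of the only remaining hydroxyl, the axial C4–OH, and with no free neighbouring hydroxyl no acyl migration can occur.

Step 15
Reactants: 20 fully protected diester lactone
Product: 21 3-O-[(E)-3,4-diacetoxycinnamoyl]-4-O-[(E)-4-acetoxycinnamoyl]-1,5-quinide (1-OH free)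
Conditions: Zn dust, AcOH/THF, rt
Reagents that add atoms: none
Why: Reductive β-elimination of the 2,2,2-trichloroethyl carbonate by zinc (Troc cleavage) followed by loss of CO2 frees the C1–OH, while aryl acetates, cinnamate esters, their alkenes and the lactone are inert to Zn/AcOH at room temperature.

Step 16
Reactants: 21 diester lactone
Product: 22 3-O-caffeoyl-4-O-p-coumaroylquinic acid (target)
Conditions: 2 M aq. HCl/THF (1:3), rt; reversed-phase purification
Reagents that add atoms: water, O
Why: Acid-catalysed hydrolysis cleaves the three aryl acetates and opens the strained γ-lactone by addition of water at C7, whereas the conjugated, hindered cinnamate esters of the secondary alcohols hydrolyse far more slowly and acid, unlike base, does not drive O4-to-O5 acyl migration, so the O3/O4 diester pattern and all four stereocentres should be kept.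

**Compound list**

1 | (R)-malic acid | O=C(O)C[C@@H](O)C(=O)O | starting material
2 | 2-[(2R,4R)-2-tert-butyl-5-oxo-1,3-dioxolan-4-yl]acetic acid | OC(=O)C[C@H]1O[C@@H](C(C)(C)C)OC1=O | intermediate
3 | allyl bromide | C=CCBr | starting material
4 | 2-[(2R,4R)-4-allyl-2-tert-butyl-5-oxo-1,3-dioxolan-4-yl]acetic acid | OC(=O)C[C@@]1(CC=C)O[C@@H](C(C)(C)C)OC1=O | intermediate
5 | 2-[(2R,4R)-4-allyl-2-tert-butyl-5-oxo-1,3-dioxolan-4-yl]acetyl chloride | ClC(=O)C[C@@]1(CC=C)O[C@@H](C(C)(C)C)OC1=O | intermediate (not isolated)
6 | (2R,5R)-5-allyl-2-tert-butyl-5-(2-oxobut-3-en-1-yl)-1,3-dioxolan-4-one | C=CC(=O)C[C@@]1(CC=C)O[C@@H](C(C)(C)C)OC1=O | intermediate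
7 | (2R,5R)-5-allyl-2-tert-butyl-5-[(2R)-2-hydroxybut-3-en-1-yl]-1,3-dioxolan-4-one | C=C[C@H](O)C[C@@]1(CC=C)O[C@@H](C(C)(C)C)OC1=O | intermediate
8 | (2R,5R,9R)-2-tert-butyl-9-hydroxy-1,3-dioxaspiro[4.5]dec-7-en-4-one | O[C@H]1C=CC[C@]2(C1)O[C@@H](C(C)(C)C)OC2=O | intermediate
9 | (2R,5S)-2-tert-butyl-7,8-epoxy-9-hydroxy-1,3-dioxaspiro[4.5]decan-4-one, oxirane oxygen cis to the 9-hydroxyl and to O1 | O[C@H]1[C@H]2O[C@H]2C[C@]3(C1)O[C@@H](C(C)(C)C)OC3=O | intermediate
10 | 4,5-epoxy-1,3-dihydroxycyclohexane-1-carboxylic acid, O1, O3 and oxirane oxygen on one face, carboxyl on the other | O[C@H]1[C@H]2O[C@H]2C[C@@](O)(C1)C(=O)O | intermediate (not isolated)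
11 | (−)-quinide, (1S,3R,4R,5R)-1,3,4-trihydroxy-6-oxabicyclo[3.2.1]octan-7-one | O[C@H]1[C@@H](O)[C@H]2C[C@@](O)(C1)C(=O)O2 | intermediate
12 | caffeic acid | O=C(O)/C=C/c1ccc(O)c(O)c1 | starting material
13 | (E)-3-(3,4-diacetoxyphenyl)prop-2-enoic acid | O=C(O)/C=C/c1ccc(OC(C)=O)c(OC(C)=O)c1 | intermediate
14 | (E)-3-(3,4-diacetoxyphenyl)prop-2-enoyl chloride | O=C(Cl)/C=C/c1ccc(OC(C)=O)c(OC(C)=O)c1 | intermediate
15 | 3-O-[(E)-3,4-diacetoxycinnamoyl]-1,5-quinide | O=C(/C=C/c1ccc(OC(C)=O)c(OC(C)=O)c1)O[C@H]1[C@@H](O)[C@H]2C[C@@](O)(C1)C(=O)O2 | intermediate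
16 | 1-O-(2,2,2-trichloroethoxycarbonyl)-3-O-[(E)-3,4-diacetoxycinnamoyl]-1,5-quinide | O=C(/C=C/c1ccc(OC(C)=O)c(OC(C)=O)c1)O[C@H]1[C@@H](O)[C@H]2C[C@@](OC(=O)OCC(Cl)(Cl)Cl)(C1)C(=O)O2 | intermediate
17 | p-coumaric acid | O=C(O)/C=C/c1ccc(O)cc1 | starting material
18 | (E)-3-(4-acetoxyphenyl)prop-2-enoic acid | O=C(O)/C=C/c1ccc(OC(C)=O)cc1 | intermediate
19 | (E)-3-(4-acetoxyphenyl)prop-2-enoyl chloride | O=C(Cl)/C=C/c1ccc(OC(C)=O)cc1 | intermediate
20 | 1-O-(2,2,2-trichloroethoxycarbonyl)-3-O-[(E)-3,4-diacetoxycinnamoyl]-4-O-[(E)-4-acetoxycinnamoyl]-1,5-quinide | O=C(/C=C/c1ccc(OC(C)=O)c(OC(C)=O)c1)O[C@H]1[C@@H](OC(=O)/C=C/c3ccc(OC(C)=O)cc3)[C@H]2C[C@@](OC(=O)OCC(Cl)(Cl)Cl)(C1)C(=O)O2 | intermediate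
21 | 3-O-[(E)-3,4-diacetoxycinnamoyl]-4-O-[(E)-4-acetoxycinnamoyl]-1,5-quinide | O=C(/C=C/c1ccc(OC(C)=O)c(OC(C)=O)c1)O[C@H]1[C@@H](OC(=O)/C=C/c3ccc(OC(C)=O)cc3)[C@H]2C[C@@](O)(C1)C(=O)O2 | intermediate
22 | 3-O-caffeoyl-4-O-p-coumaroylquinic acid (O1, O3, O4 cis; O5 and carboxyl trans to them) | O=C(/C=C/c1ccc(O)cc1)O[C@H]1[C@H](O)C[C@](O)(C(=O)O)C[C@H]1OC(=O)/C=C/c1ccc(O)c(O)c1 | target

**Step count**

Total: 16 steps. Longest linear sequence: 12 steps (steps 1–7, 10, 11, 14, 15, 16).

**Steps most likely to fail**

Step 4. The risk is poor facial selectivity in the hydride transfer, because an unsubstituted vinyl group and a β-branched methylene may differ too little in size for the oxazaborolidine. A second risk is loss of the acetal if the new alkoxide attacks the dioxolanone carbonyl during work-up. The fallback sets out from acid chloride 5 (made from 4 as in step 3). Coupling with ethynyltrimethylsilane (PdCl2(PPh3)2, CuI, Et3N, THF) would give the trimethylsilyl ynone F1. Asymmetric transfer hydrogenation with RuCl[(R,R)-TsDPEN](p-cymene) in 2-propanol, which tells alkynyl from alkyl electronically and not by size, should then give the (R)-propargylic alcohol F2. Buffered desilylation (Bu4NF, AcOH, THF, 0 °C) would give the terminal alkynol F3, and semihydrogenation (H2, Pd/CaCO3 poisoned with Pb(OAc)2, quinoline) would return to the route at 7.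

Step 11. The risk is wrong site selectivity: the chloroformate may react at the axial O4 instead of, or as well as, the tertiary O1. The fallback sets out from 11 and replaces steps 10 and 11. The cis-3,4-diol would first be tied up (2,2-dimethoxypropane, cat. p-TsOH, acetone) as 3,4-O-isopropylidene-1,5-quinide F5, which leaves O1 as the only hydroxyl. Carbonate formation (TrocCl, pyridine, DMAP) would give 1-O-Troc-3,4-O-isopropylidene-1,5-quinide F6. Aqueous CF3CO2H would release the diol as 1-O-Troc-1,5-quinide F7. Acylation with 14 (1.0 equiv, pyridine, −20 °C) at the equatorial O3 would come back to the route at 16.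

Step 10. The risk is acylation spreading over O3, O1 and O4, or double acylation, because kinetic discrimination among three hydroxyls with one equivalent of acid chloride may be incomplete. The fallback sets out from 11. Heating with Bu2SnO in methanol and evaporation would give 3,4-O-dibutylstannylene-1,5-quinide F4, in which the equatorial oxygen of the cis-diol is the activated one and O1 is not engaged. Addition of 14 (1.0 equiv, toluene/DMF, 0 °C) should then acylate O3 only and, after aqueous work-up, come back to the route at 15.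

**Further compounds**

F1 | step 4 | (2R,5R)-5-allyl-2-tert-butyl-5-[2-oxo-4-(trimethylsilyl)but-3-yn-1-yl]-1,3-dioxolan-4-one | C[Si](C)(C)C#CC(=O)C[C@@]1(CC=C)O[C@@H](C(C)(C)C)OC1=O
F2 | step 4 | (2R,5R)-5-allyl-2-tert-butyl-5-[(2R)-2-hydroxy-4-(trimethylsilyl)but-3-yn-1-yl]-1,3-dioxolan-4-one | C[Si](C)(C)C#C[C@H](O)C[C@@]1(CC=C)O[C@@H](C(C)(C)C)OC1=O
F3 | step 4 | (2R,5R)-5-allyl-2-tert-butyl-5-[(2R)-2-hydroxybut-3-yn-1-yl]-1,3-dioxolan-4-one | C#C[C@H](O)C[C@@]1(CC=C)O[C@@H](C(C)(C)C)OC1=O
F4 | step 10 | 3,4-O-dibutylstannylene-1,5-quinide | CCCC[Sn]3(CCCC)O[C@H]1[C@@H](O3)[C@H]2C[C@@](O)(C1)C(=O)O2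
F5 | step 11 | 3,4-O-isopropylidene-1,5-quinide | CC3(C)O[C@H]1[C@@H](O3)[C@H]2C[C@@](O)(C1)C(=O)O2
F6 | step 11 | 1-O-(2,2,2-trichloroethoxycarbonyl)-3,4-O-isopropylidene-1,5-quinide | CC3(C)O[C@H]1[C@@H](O3)[C@H]2C[C@@](OC(=O)OCC(Cl)(Cl)Cl)(C1)C(=O)O2
F7 | step 11 | 1-O-(2,2,2-trichloroethoxycarbonyl)-1,5-quinide | O[C@H]1[C@@H](O)[C@H]2C[C@@](OC(=O)OCC(Cl)(Cl)Cl)(C1)C(=O)O2
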